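(The numbers in the tables are calculated for an exercise; noise was put on by code.)

We have to decide when to stop this flask so that it holds the most single product, and its charges are those of the red run.

| flask | starting material | reagent | remark | time |
|---|---|---|---|---|
| red | 0.30 M | 0.39 M | the very flask that is asked about, followed so far |  |
| grey | 0.15 M | 0.39 M | run made earlier |  |
| flask | 0.30 M | 0.390 M |  | 15 d |

| run | time / d | single product / % | starting material / % |
|---|---|---|---|
| red | 0.125 | 8.8 | 47.9 |
| red | 0.333 | 10.4 | 20.1 |
| red | 0.625 | 11.2 | 11.0 |
| red | 1.25 | 10.4 | 3.0 |
| red | 3.00 | 6.0 | 0.7 |
| grey | 0.125 | 11.3 | 61.5 |
| grey | 0.333 | 17.7 | 29.9 |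
| grey | 0.833 | 17.7 | 9.9 |
| grey | 2.50 | 11.8 | 0 |
| grey | 6.00 | 4.5 | 0 |

(standard deviation of a reading: 1 percentage point)

* when, up to 15 d, the flask holds most single product
* the amount of single product, in percent of the starting material charged, at that time
* the first time at which single product reaches 5.9%, in the same percent

- the analysis behind the earlier runs scatters by 1 percentage point, standard deviation

I treat the peak as a crossing: single product rises while it is made faster than it is lost, and it peaks where the two rates meet. The making side can be read from grey. By 0.125 d grey held 11.3% of single product, while its starting material averaged about 80.8%. That gives 1.12 d⁻¹: this is the apparent making constant, single product found per day for each unit of starting material present, counted net of whatever was lost meanwhile, an apparent pseudo-first-order constant at this reagent charge and a reading from grey.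

The forecast follows the red curve and says 0.7 d, 11% and 0.065 d, on the ground that “The product peak is broad”. I dispute the time. Red's late readings show single product falling at 0.314 d⁻¹. A peak at red's highest reading, 0.625 d, would instead need a loss constant equal to the apparent making constant times c(starting material)/c(single product), which is roughly 1.10 d⁻¹, faster. So by these readings single product is lost faster near red's peak than in red's tail.

Red itself reads 10.4% at both 0.333 d and 1.25 d, which brackets the crossing in this flask within the scatter. I commit to the geometric middle of that bracket, 0.645 d, a little earlier than the forecast.

The flask gives 0.533 d, 11.7% and 0.0651 d.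

    starting material + reagent → single product + by-product (k = 0.148 L mol⁻¹ h⁻¹)
    reagent + single product → bis adduct + by-product (k = 0.0496 L mol⁻¹ h⁻¹)
    starting material + single product → side product (k = 0.889 L mol⁻¹ h⁻¹)
    2 starting material → homo dimer (k = 0.435 L mol⁻¹ h⁻¹)

The forecast's time is late, and so is my middle, yet the forecast's view holds on the plateau: the flask stays near its best until 0.929 d, beyond 0.7 d. At the peak the flask has 12.0% of starting material, so the apparent making constant calls for a rough loss constant of 1.15 d⁻¹. The first step's constant goes with the reagent charge, so the apparent making constant becomes 0.660 d⁻¹ in the neighbour flask with 0.23 M of reagent, and the flask's best scaled the same way gives 6.92%, where that neighbour holds 7.65%.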